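## Structural features

The target is a flavonol: a 4H-chromen-4-one (rings A and C) with a hydroxyl at C3 and a benzene ring (ring B) attached through the C2–C1' bond. Ring A carries a methyl group at C6 and a hydroxyl at C7. Ring B is substituted at four neighbouring positions: the chromone at C1', a prenyl (3-methylbut-2-en-1-yl) group at C2', and hydroxyls at C3' and C4'; C5' and C6' are CH. There is no stereocentre, so the problem is one of regiochemistry and functional-group tolerance only. The fragile groups are the prenyl alkene (acid can make it cyclise onto the C3' hydroxyl to a dimethylchroman; it also excludes hydrogenolysis, strong Lewis acids and electrophilic oxidants late in the route), the catechol and the 3-hydroxy-4-pyranone (air oxidation in base, metal chelation), and chromone C2 (addition of nucleophiles, ring opening). The real difficulty is ring B, where the prenyl group is wedged between the C1'–C2 bond and the C3' oxygen; this pattern is awkward to reach by substitution on a benzene ring. The key step uses the fact that C3' (OH) lies between the prenyl carbon C2' and the oxygenated C4', while C5' and C6' are unsubstituted. C3' to C6' therefore map onto the four carbons of a 3-alkoxyfuran, the furan ring oxygen becomes the C3' hydroxyl, and C1'/C2' map onto an alkyne carrying the chromone at one end and the prenyl CH2 at the other.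

## Logic of the disconnections

19 to 18. The O–CH2 bonds of the two methoxymethyl acetals on O3 and O7 are cut last. This leaves only an acetal exchange as the final operation on the fully functionalised molecule. The forward step must use acid weak enough to spare the prenyl group beside the free C3' hydroxyl.

18 to 17. The O–CH3 bond at C4' is cut. The methyl group is the residue of the alkoxy substituent that steers the ring B construction, so it is treated as a protecting group. The forward step must be nucleophilic, not Lewis acidic, because of the prenyl alkene, and it must leave the two acetals in place so that no further anionic oxygen is generated on the chromone during the cleavage.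

17 to 14 and 15 (through 16). The C1'–C6' and C2'–C3' bonds of ring B are cut, and the C3' hydroxyl is traced back to an oxygen bridge between C3' and C6'. This removes the whole tetrasubstituted arene and replaces it by an internal alkyne and a five-membered heteroaromatic diene. The forward step must deliver one orientation in the cycloaddition and one sense of bridge opening; both are expected to be set by the alkoxy group of 15. It must also work on an alkyne activated only through the chromone.

14 to 10 and 13. The bond between chromone C2 and the alkyne carbon is cut, an sp2–sp bond made reliably by cross-coupling. This separates the heterocycle from a seven-carbon enyne. The forward step must avoid nucleophilic amines, which would displace the halide at C2, and strong base, which would isomerise the CH2 group lying between alkyne and alkene.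

13 to 11 and 12. The bond between the alkyne carbon and the propargylic CH2 is cut, giving a two-carbon alkynyl nucleophile and a five-carbon allylic electrophile. The forward step must substitute at the primary carbon of the allylic system.

10 to 8. The C2–I bond is cut. C2–H is the most acidic C–H of 8 and is flanked by a coordinating acetal oxygen, so deprotonative metalation is the natural way to functionalise it. The base must be non-nucleophilic and selective for C2 over C8, the arene position between two oxygens.

8 to 7 to 5. The O3–CH2 acetal bond and then the C3–O bond are cut, which traces the C3 oxygen back to oxidation of the C2=C3 bond of a simple chromone. The forward oxidation must act on an electron-poor enol ether double bond without harming the acetal on ring A.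

5 to 3. O1–C2 and C2–C3 are cut: C2 is a one-carbon unit inserted between the phenol oxygen and the methyl of an ortho-hydroxyacetophenone. The forward cyclisation needs acid mild enough for the aryl acetal.

3 to 2 to 1. The O7–CH2 acetal bond and then the aryl–acyl bond (C4a–C4) are cut, leading back to a dihydric phenol. The forward acylation must go para to one hydroxyl and ortho to the other, and the protection must distinguish the free hydroxyl from the chelated one.

## Other disconnections considered

Alternative 1: The cut is the C3–C4 bond of ring C, made at the dihydroflavonol oxidation level. The racemic dialdehyde A1 has the ring A salicylaldehyde oxygen bound to an α-formyl benzylic carbon that carries a finished ring B. With a triazolium-derived carbene and DBU, the aryl aldehyde would become the acyl anion equivalent and add to the aliphatic aldehyde, giving the 3-hydroxychroman-4-one A2 as a mixture of diastereomers. Dehydrogenation of A2 removes both centres and would give the flavonol tris(methoxymethyl) ether A3, from which acid would release 19.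
- In its favour: it is organocatalytic and mild, and compatible with acetals and the prenyl alkene. The ring-forming step itself creates the C3 oxygen. On this point it is better than the chosen plan, which needs a separate epoxidation and isomerisation (step 4). Its end-game of one deprotection is also better than the two steps needed here.
- Against it: A1 is an α-aryloxy-α-aryl aldehyde, prone to enolisation and aldol self-condensation under DBU. Its assembly needs O-alkylation of a phenol by a hindered secondary benzylic electrophile next to the prenyl group. The carbene must select the electron-rich, para-alkoxy aryl aldehyde over the more electrophilic aliphatic one. A2 must then be oxidised without touching the prenyl alkene.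
- Comparison: structurally, ring B with its four adjacent substituents still has to be made separately by directed metalation, so the hardest problem is only moved, whereas the chosen plan builds that ring with its regiochemistry set by the diene. Mechanistically, the benzoin closure rests on a known reaction type and is the better of the two on that count. In step economy the two are about equal (ten to eleven operations), since the saved hydroxylation is spent on ring B and on the dehydrogenation.

Alternative 2: The cut takes C2 out as carbon monoxide and breaks C1'–C2, C2–C3 and O1–C2. The aryl bromide A4, CO and the acetophenone 3 would react under Pd(OAc)2, 1,4-bis(diphenylphosphino)butane and DBU. An aroyl–palladium species acylates 3, the resulting ester or diketone equilibrates under the base, and cyclodehydration gives the flavone A5.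
- In its favour: three bonds and ring C are formed in one operation by a known reaction type. The plan is highly convergent and uses 3, which the chosen route also makes in two steps. In step economy it is better than the chosen plan (about eight steps against eleven), and in precedent for the ring-forming step it is also better.
- Against it: A5 has no oxygen at C3. A further hydroxylation is needed to reach A3 (C3 metalation, borylation and oxidation); dioxirane epoxidation is excluded by the prenyl alkene. Oxidative addition must occur at an electron-rich bromide flanked by the prenyl group. The aroyl–palladium intermediate has the prenyl alkene within reach for an intramolecular insertion to an indanone. Pressurised CO at high temperature is required.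
- Comparison: structurally the chosen plan carries the C3 oxygen from an early stage and does not need a prefabricated ring B, while this alternative must make A4 by metalation next to bromine. Its risk lies in the late C3 oxidation and the hindered carbonylation, and is no longer in ring B formation.

Alternative 3: The cut is O1–C8a. The 2-alkoxy-1,3-diketone A6 carries fluorine ortho to the ring A carbonyl. With K2CO3 in DMF, the enolate oxygen on the ring B carbonyl would displace fluoride by addition–elimination, closing the six-membered ring C and giving A7, the tetrakis(methoxymethyl) ether of 19.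
- In its favour: it is metal-free, all four oxygens are in place, and A7 needs one acid step and no methyl ether cleavage. This end-game is better than that of the chosen plan. The closure is a known reaction type for chromones, so in reliability of type it is at least the equal of the chosen key step.
- Against it: the fluorinated carbon is only weakly activated. The alkoxy group para to the carbonyl reduces its acceptor strength and the methyl group para to fluorine is donating, so heat would be needed, under which 2-alkoxy-1,3-diketones can undergo retro-Claisen cleavage. A6 needs a fluorinated ring A acid derivative that is not a simple commercial compound, and a crossed Claisen acylation with a hindered ortho-prenyl aroyl partner.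
- Comparison: ring B again has to be prefabricated. In step economy it is about equal to or slightly longer than the chosen plan.

Key step: step 9

Assumption: 15 is kept as the diene because it is the 3-alkoxyfuran that can be purchased; the C4' methyl ether it leaves behind is treated as a protecting group and removed with a thiolate. The structures of 14 and 17 were checked atom by atom against the target and need no correction. Compounds 6 and 16 are racemic; one enantiomer is drawn.

## Route

Step 1
Reactants: 1 4-methylbenzene-1,3-diol (4-methylresorcinol)
Product: 2 1-(2,4-dihydroxy-5-methylphenyl)ethan-1-one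
Conditions: AcOH, BF3·OEt2, 90 °C; then H2O
Reagents that add atoms: acetic acid, CC(=O)O
Why: Friedel–Crafts (Nencki-type) C-acylation of a resorcinol; the position para to one hydroxyl and ortho to the other is the most nucleophilic and least hindered site, the position between the two hydroxyls is crowded, and the ortho-hydroxy ketone is held as its boron chelate until work-up.

Step 2
Reactants: 2 1-(2,4-dihydroxy-5-methylphenyl)ethan-1-one
Product: 3 1-[2-hydroxy-4-(methoxymethoxy)-5-methylphenyl]ethan-1-one
Conditions: MOMCl (1.05 equiv), K2CO3, acetone, 0 °C → rt
Reagents that add atoms: chloromethyl methyl ether (MOMCl), COCCl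
Why: Williamson-type O-alkylation; the hydroxyl para to the acetyl group is the more acidic and is free, whereas the ortho hydroxyl is hydrogen-bonded to the carbonyl, so monoprotection at the future O7 is expected.

Step 3
Reactants: 3 1-[2-hydroxy-4-(methoxymethoxy)-5-methylphenyl]ethan-1-one
Product: 5 7-(methoxymethoxy)-6-methyl-4H-chromen-4-one, via enaminone 4 (not isolated)
Conditions: DMF–DMA, PhMe, 90 °C; then AcOH, 50 °C
Reagents that add atoms: N,N-dimethylformamide dimethyl acetal, COC(OC)N(C)C
Why: Enaminone formation at the methyl ketone, then acid-promoted addition of the phenol to the β-carbon and loss of dimethylamine (enaminone route to chromones); acetic acid is strong enough for the cyclisation and too weak to cleave the aryl MOM ether.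

Step 4
Reactants: 5 7-(methoxymethoxy)-6-methyl-4H-chromen-4-one
Product: 7 3-hydroxy-7-(methoxymethoxy)-6-methyl-4H-chromen-4-one, via chromone 2,3-epoxide 6 (not isolated)
Conditions: DMDO (acetone), CH2Cl2, 0 °C → rt; then p-TsOH·H2O (5 mol %), CH2Cl2, rt
Reagents that add atoms: dimethyldioxirane, CC1(C)OO1
Why: Dioxirane epoxidation of the chromone C2=C3 bond, then acid-catalysed opening at C2 (oxocarbenium ion stabilised by O1) and loss of the C3 proton gives the 3-hydroxychromone; the two centres of 6 are cis by ring constraint, racemic, and both vanish in the isomerisation.

Step 5
Reactants: 7 3-hydroxy-7-(methoxymethoxy)-6-methyl-4H-chromen-4-one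
Product: 8 3,7-bis(methoxymethoxy)-6-methyl-4H-chromen-4-one
Conditions: MOMCl, K2CO3, acetone, 50 °C
Reagents that add atoms: chloromethyl methyl ether (MOMCl), COCCl
Why: O-alkylation of the acidic enolic 3-hydroxyl; the acetal removes the acidic proton before metalation and then serves as a coordinating group next to C2.

Step 6
Reactants: 8 3,7-bis(methoxymethoxy)-6-methyl-4H-chromen-4-one
Product: 10 2-iodo-3,7-bis(methoxymethoxy)-6-methyl-4H-chromen-4-one, via C2-magnesiated chromone 9 (not isolated)
Conditions: TMPMgCl·LiCl (1.2 equiv), THF, −40 °C; then I2, −40 °C → rt
Reagents that add atoms: iodine, II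
Why: Directed deprotonative magnesiation of a chromone with a hindered, non-nucleophilic amide base, then iodinolysis; C2–H is the most acidic C–H (sp2, next to O1, flanked by the coordinating 3-OMOM group), and the magnesium derivative is less prone than a lithium one to fragmentation or carbonyl attack.

Step 7
Reactants: 11 ethynylmagnesium bromide; 12 1-bromo-3-methylbut-2-ene (prenyl bromide)
Product: 13 5-methylhex-4-en-1-yne
Conditions: CuCl (5 mol %), THF, 0 °C → 50 °C
Reagents that add atoms: none
Why: Copper-catalysed allylic substitution of a primary allylic bromide by an alkynyl Grignard reagent; attack at the unhindered primary carbon gives the linear 1,4-enyne, which is volatile and best carried on as a distilled solution.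

Step 8
Reactants: 10 2-iodo-3,7-bis(methoxymethoxy)-6-methyl-4H-chromen-4-one; 13 5-methylhex-4-en-1-yne
Product: 14 3,7-bis(methoxymethoxy)-6-methyl-2-(5-methylhex-4-en-1-yn-1-yl)-4H-chromen-4-one
Conditions: Pd(PPh3)2Cl2 (3 mol %), CuI (5 mol %), Et3N (3 equiv), THF, rt, degassed
Reagents that add atoms: none
Why: Sonogashira coupling of an activated alkenyl iodide with a terminal alkyne; a tertiary amine is used because it cannot displace the iodide at C2 by addition–elimination, and room temperature limits isomerisation of the doubly activated CH2 group of the product.

Step 9
Reactants: 14 3,7-bis(methoxymethoxy)-6-methyl-2-(5-methylhex-4-en-1-yn-1-yl)-4H-chromen-4-one; 15 3-methoxyfuran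
Product: 17 2-[3-hydroxy-4-methoxy-2-(3-methylbut-2-en-1-yl)phenyl]-3,7-bis(methoxymethoxy)-6-methyl-4H-chromen-4-one, via oxanorbornadiene cycloadduct 16 (not isolated)
Conditions: 15 (5 equiv), BHT (cat.), PhMe, 90 °C, sealed tube; concentrate; then CSA (10 mol %), CH2Cl2, 0 °C
Reagents that add atoms: none
Why: Proposed new method: the electron-rich diene 15 and the alkyne of 14, polarised as a vinylogous ynone through C2=C3–C4=O, should combine in a normal-demand, asynchronous [4+2] cycloaddition in which furan C2 (the most nucleophilic carbon, between the ring oxygen and the methoxy-bearing carbon) bonds to the alkyne carbon remote from the chromone, and acid then cleaves the bridging C–O bond at the bridgehead whose cation is a vinylogous oxocarbenium ion, after which proton loss gives the arene; the closest known reaction type is the Diels–Alder reaction of 3-alkoxyfurans with acetylenic esters and ketones followed by acid opening of the 7-oxanorbornadiene to a phenol, which has not been shown for an alkyne activated only through a chromone. Ring B is closed by an intermolecular [4+2] cycloaddition that forms C1'–C6' and C2'–C3', not by cyclisation of a chain, and the oxygen bridge of 16 is then released from C6' by ionisation and deprotonation at C3'. The two bridgehead centres of 16 are racemic, transient and destroyed on aromatisation, so no stereocentre needs control. Regioselectivity is needed in both events and the methoxy group should secure it: it makes furan C2 the nucleophilic terminus, and it stabilises a cation at C6' but not at C3', so the hydroxyl ends on C3' next to the prenyl carbon. Chemoselectivity for the alkyne over the trisubstituted prenyl alkene and the tetrasubstituted C2=C3 bond is expected because neither is an activated dienophile. Heat without a strong Lewis acid is chosen so that the acid-labile furan, the acetals and the CH2 group of 14 are not exposed to conditions that favour conjugate addition with re-aromatisation of the furan over cycloaddition. The catalytic, anhydrous acid is added only after excess 15 has been removed, and aromatisation makes the sequence irreversible.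

Step 10
Reactants: 17 2-[3-hydroxy-4-methoxy-2-(3-methylbut-2-en-1-yl)phenyl]-3,7-bis(methoxymethoxy)-6-methyl-4H-chromen-4-one
Product: 18 2-[3,4-dihydroxy-2-(3-methylbut-2-en-1-yl)phenyl]-3,7-bis(methoxymethoxy)-6-methyl-4H-chromen-4-one
Conditions: NaSEt (6 equiv), DMF, 120 °C; then dilute HCl, 0 °C, to pH 5
Reagents that add atoms: none
Why: SN2 demethylation of an aryl methyl ether by a thiolate; O4' is para to the electron-poor chromone C2, so the departing phenoxide is a vinylogous carboxylate and should leave even though the neighbouring C3' hydroxyl is ionised, while the acetals, the prenyl alkene and the hindered, donor-substituted C2 tolerate the non-acidic medium.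

Step 11
Reactants: 18 2-[3,4-dihydroxy-2-(3-methylbut-2-en-1-yl)phenyl]-3,7-bis(methoxymethoxy)-6-methyl-4H-chromen-4-one
Product: 19 2-[3,4-dihydroxy-2-(3-methylbut-2-en-1-yl)phenyl]-3,7-dihydroxy-6-methyl-4H-chromen-4-one
Conditions: HCl (1 M), MeOH, rt → 40 °C, degassed
Reagents that add atoms: none
Why: Acid-catalysed acetal exchange transfers both methoxymethyl groups to methanol; dilute acid at low temperature suffices for MOM ethers and should be too weak to protonate the trisubstituted prenyl alkene at a competitive rate, so cyclisation onto the C3' hydroxyl should stay minor.

## Compound list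

1 | 4-methylbenzene-1,3-diol (4-methylresorcinol) | Cc1ccc(O)cc1O | starting material
2 | 1-(2,4-dihydroxy-5-methylphenyl)ethan-1-one | CC(=O)c1cc(C)c(O)cc1O | intermediate
3 | 1-[2-hydroxy-4-(methoxymethoxy)-5-methylphenyl]ethan-1-one | CC(=O)c1cc(C)c(OCOC)cc1O | intermediate
4 | (E)-3-(dimethylamino)-1-[2-hydroxy-4-(methoxymethoxy)-5-methylphenyl]prop-2-en-1-one | CN(C)/C=C/C(=O)c1cc(C)c(OCOC)cc1O | intermediate (not isolated)
5 | 7-(methoxymethoxy)-6-methyl-4H-chromen-4-one | COCOc1cc2occc(=O)c2cc1C | intermediate
6 | 2,3-epoxy-7-(methoxymethoxy)-6-methylchroman-4-one, racemic, cis-fused epoxide | COCOc1cc2O[C@H]3O[C@H]3C(=O)c2cc1C | intermediate (not isolated)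
7 | 3-hydroxy-7-(methoxymethoxy)-6-methyl-4H-chromen-4-one | COCOc1cc2occ(O)c(=O)c2cc1C | intermediate
8 | 3,7-bis(methoxymethoxy)-6-methyl-4H-chromen-4-one | COCOc1cc2occ(OCOC)c(=O)c2cc1C | intermediate
9 | [3,7-bis(methoxymethoxy)-6-methyl-4-oxo-4H-chromen-2-yl]magnesium chloride (as its LiCl complex) | COCOc1cc2oc([Mg]Cl)c(OCOC)c(=O)c2cc1C | intermediate (not isolated)
10 | 2-iodo-3,7-bis(methoxymethoxy)-6-methyl-4H-chromen-4-one | COCOc1cc2oc(I)c(OCOC)c(=O)c2cc1C | intermediate
11 | ethynylmagnesium bromide | C#C[Mg]Br | starting material
12 | 1-bromo-3-methylbut-2-ene (prenyl bromide) | CC(C)=CCBr | starting material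
13 | 5-methylhex-4-en-1-yne | CC(C)=CCC#C | intermediate
14 | 3,7-bis(methoxymethoxy)-6-methyl-2-(5-methylhex-4-en-1-yn-1-yl)-4H-chromen-4-one | CC(C)=CCC#Cc1oc2cc(OCOC)c(C)cc2c(=O)c1OCOC | intermediate
15 | 3-methoxyfuran | COc1ccoc1 | starting material
16 | 2-[5-methoxy-3-(3-methylbut-2-en-1-yl)-7-oxabicyclo[2.2.1]hepta-2,5-dien-2-yl]-3,7-bis(methoxymethoxy)-6-methyl-4H-chromen-4-one, racemic | COC1=C[C@H]2O[C@@H]1C(CC=C(C)C)=C2c1oc2cc(OCOC)c(C)cc2c(=O)c1OCOC | intermediate (not isolated)
17 | 2-[3-hydroxy-4-methoxy-2-(3-methylbut-2-en-1-yl)phenyl]-3,7-bis(methoxymethoxy)-6-methyl-4H-chromen-4-one | CC(C)=CCc1c(-c2oc3cc(OCOC)c(C)cc3c(=O)c2OCOC)ccc(OC)c1O | intermediate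
18 | 2-[3,4-dihydroxy-2-(3-methylbut-2-en-1-yl)phenyl]-3,7-bis(methoxymethoxy)-6-methyl-4H-chromen-4-one | CC(C)=CCc1c(-c2oc3cc(OCOC)c(C)cc3c(=O)c2OCOC)ccc(O)c1O | intermediate
19 | 2-[3,4-dihydroxy-2-(3-methylbut-2-en-1-yl)phenyl]-3,7-dihydroxy-6-methyl-4H-chromen-4-one | CC(C)=CCc1c(-c2oc3cc(O)c(C)cc3c(=O)c2O)ccc(O)c1O | target

## Step count and least certain steps

Total step count: 11. Longest linear sequence: 10 steps (steps 1 to 6 and 8 to 11); step 7 is a one-step side branch.

Step 9 (key step, proposed new method). The most likely failure is insufficient dienophile reactivity. The alkyne is activated only through a vinylogous ester and is further damped by the C3 alkoxy donor, so oligomerisation of 15 or cycloreversion may outrun product formation. If acid or Lewis acid is used to accelerate it, stepwise conjugate addition of furan C2 followed by re-aromatisation of the furan may replace cycloaddition. On acid treatment, hydrolysis of the enol ether or bridge opening in the other sense may compete with the desired aromatisation. Within the same approach, pressure of about 10 kbar at room temperature is the first recourse. The fallback uses known chemistry and joins a finished ring B to C2 by Suzuki–Miyaura coupling; it sets out from 10 and returns to the route at 19. Commercial 4-bromobenzene-1,2-diol F1 would be protected (MOMCl, iPr2NEt, CH2Cl2) to 4-bromo-1,2-bis(methoxymethoxy)benzene F2. Deprotonation between bromine and the adjacent acetal oxygen with lithium diisopropylamide, LiN(iPr)2, at −78 °C, transmetalation with CuBr·SMe2 and allylation with 12 would give 1-bromo-3,4-bis(methoxymethoxy)-2-(3-methylbut-2-en-1-yl)benzene F3 (the same compound as A4). Bromine–lithium exchange (n-BuLi, −78 °C) and quench with 2-isopropoxy-4,4,5,5-tetramethyl-1,3,2-dioxaborolane would give 2-[3,4-bis(methoxymethoxy)-2-(3-methylbut-2-en-1-yl)phenyl]-4,4,5,5-tetramethyl-1,3,2-dioxaborolane F4. Coupling of F4 with 10 (Pd(OAc)2, SPhos, K3PO4, toluene/water, 80 °C) would give 3,7-bis(methoxymethoxy)-6-methyl-2-[3,4-bis(methoxymethoxy)-2-(3-methylbut-2-en-1-yl)phenyl]-4H-chromen-4-one F5 (the same compound as A7). HCl in methanol as in step 11 would release 19.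

Step 10. Demethylation may be retarded because the C3' hydroxyl is ionised first, so the leaving group is formally a catechol dianion. The more forcing conditions this invites could bring thiolate addition at chromone C2 with ring opening, or loss of the 3-O acetal, which would further deactivate the system. The fallback masks the C3' hydroxyl before the thiolate step; it sets out from 17 and returns at 19. MOMCl and K2CO3 in acetone would give 2-[4-methoxy-3-(methoxymethoxy)-2-(3-methylbut-2-en-1-yl)phenyl]-3,7-bis(methoxymethoxy)-6-methyl-4H-chromen-4-one F8. NaSEt in DMF would then cleave the methyl ether from a neutral substrate to give 2-[4-hydroxy-3-(methoxymethoxy)-2-(3-methylbut-2-en-1-yl)phenyl]-3,7-bis(methoxymethoxy)-6-methyl-4H-chromen-4-one F9. Methanolic HCl would remove all three acetals to give 19.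

Step 8. The CH2 group between alkyne and alkene is propargylic, allylic and, in the product, vinylogously α to a carbonyl, so base-induced prototropic isomerisation to an allene or conjugated dienyne is the main danger. Oxidative homocoupling of 13 and amine attack at C2 of 10 are lesser ones. The fallback is a base-free Stille coupling; it sets out from 13 (with 10) and returns at 14. Deprotonation of 13 with n-BuLi at −78 °C and quench with Bu3SnCl would give tributyl(5-methylhex-4-en-1-yn-1-yl)stannane F6, which would be coupled with 10 using Pd(PPh3)4 in toluene at 60 °C.

Step 6. Metalation may occur partly at C8, the arene position between O1 and the 7-O acetal, or the C2-metalated pyranone may fragment on warming before it is trapped. The fallback replaces deprotonation by electrophilic substitution; it sets out from 7 and returns at 10. The free enol 7 would be iodinated at C2, the position next to the enolic hydroxyl (as in the halogenation of kojic acid), with N-iodosuccinimide in MeCN at 0 °C to give 3-hydroxy-2-iodo-7-(methoxymethoxy)-6-methyl-4H-chromen-4-one F7. O-alkylation with MOMCl and K2CO3 would then give 10.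

Step 11. Acid may promote addition of the C3' hydroxyl to the prenyl alkene (chroman formation) or Markovnikov addition of methanol before both acetals are gone. The fallback blocks the catechol as esters during the acid step; it sets out from 18 and returns at 19. Pivaloyl chloride, Et3N and DMAP would give 4-[3,7-bis(methoxymethoxy)-6-methyl-4-oxo-4H-chromen-2-yl]-3-(3-methylbut-2-en-1-yl)-1,2-phenylene bis(2,2-dimethylpropanoate) F10. Methanolic HCl at room temperature would remove the acetals while the hindered esters persist, giving 4-(3,7-dihydroxy-6-methyl-4-oxo-4H-chromen-2-yl)-3-(3-methylbut-2-en-1-yl)-1,2-phenylene bis(2,2-dimethylpropanoate) F11. K2CO3 in methanol under argon would then cleave the aryl esters to give 19.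

## Further compounds

F1 | step 9 | 4-bromobenzene-1,2-diol | Oc1ccc(Br)cc1O
F2 | step 9 | 4-bromo-1,2-bis(methoxymethoxy)benzene | COCOc1ccc(Br)cc1OCOC
F3 | step 9 | 1-bromo-3,4-bis(methoxymethoxy)-2-(3-methylbut-2-en-1-yl)benzene | CC(C)=CCc1c(Br)ccc(OCOC)c1OCOC
F4 | step 9 | 2-[3,4-bis(methoxymethoxy)-2-(3-methylbut-2-en-1-yl)phenyl]-4,4,5,5-tetramethyl-1,3,2-dioxaborolane | CC(C)=CCc1c(B2OC(C)(C)C(C)(C)O2)ccc(OCOC)c1OCOC
F5 | step 9 | 3,7-bis(methoxymethoxy)-6-methyl-2-[3,4-bis(methoxymethoxy)-2-(3-methylbut-2-en-1-yl)phenyl]-4H-chromen-4-one | CC(C)=CCc1c(-c2oc3cc(OCOC)c(C)cc3c(=O)c2OCOC)ccc(OCOC)c1OCOC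
F6 | step 8 | tributyl(5-methylhex-4-en-1-yn-1-yl)stannane | CCCC[Sn](CCCC)(CCCC)C#CCC=C(C)C
F7 | step 6 | 3-hydroxy-2-iodo-7-(methoxymethoxy)-6-methyl-4H-chromen-4-one | COCOc1cc2oc(I)c(O)c(=O)c2cc1C
F8 | step 10 | 2-[4-methoxy-3-(methoxymethoxy)-2-(3-methylbut-2-en-1-yl)phenyl]-3,7-bis(methoxymethoxy)-6-methyl-4H-chromen-4-one | CC(C)=CCc1c(-c2oc3cc(OCOC)c(C)cc3c(=O)c2OCOC)ccc(OC)c1OCOC
F9 | step 10 | 2-[4-hydroxy-3-(methoxymethoxy)-2-(3-methylbut-2-en-1-yl)phenyl]-3,7-bis(methoxymethoxy)-6-methyl-4H-chromen-4-one | CC(C)=CCc1c(-c2oc3cc(OCOC)c(C)cc3c(=O)c2OCOC)ccc(O)c1OCOC
F10 | step 11 | 4-[3,7-bis(methoxymethoxy)-6-methyl-4-oxo-4H-chromen-2-yl]-3-(3-methylbut-2-en-1-yl)-1,2-phenylene bis(2,2-dimethylpropanoate) | CC(C)=CCc1c(-c2oc3cc(OCOC)c(C)cc3c(=O)c2OCOC)ccc(OC(=O)C(C)(C)C)c1OC(=O)C(C)(C)C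
F11 | step 11 | 4-(3,7-dihydroxy-6-methyl-4-oxo-4H-chromen-2-yl)-3-(3-methylbut-2-en-1-yl)-1,2-phenylene bis(2,2-dimethylpropanoate) | CC(C)=CCc1c(-c2oc3cc(O)c(C)cc3c(=O)c2O)ccc(OC(=O)C(C)(C)C)c1OC(=O)C(C)(C)C
A1 | alternative 1 | 2-[2-formyl-5-(methoxymethoxy)-4-methylphenoxy]-2-[3,4-bis(methoxymethoxy)-2-(3-methylbut-2-en-1-yl)phenyl]acetaldehyde, racemic | CC(C)=CCc1c(C(C=O)Oc2cc(OCOC)c(C)cc2C=O)ccc(OCOC)c1OCOC
A2 | alternative 1 | 3-hydroxy-7-(methoxymethoxy)-6-methyl-2-[3,4-bis(methoxymethoxy)-2-(3-methylbut-2-en-1-yl)phenyl]chroman-4-one, racemic mixture of cis and trans isomers | CC(C)=CCc1c(C2Oc3cc(OCOC)c(C)cc3C(=O)C2O)ccc(OCOC)c1OCOC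
A3 | alternative 1 | 3-hydroxy-7-(methoxymethoxy)-6-methyl-2-[3,4-bis(methoxymethoxy)-2-(3-methylbut-2-en-1-yl)phenyl]-4H-chromen-4-one | CC(C)=CCc1c(-c2oc3cc(OCOC)c(C)cc3c(=O)c2O)ccc(OCOC)c1OCOC
A4 | alternative 2 | 1-bromo-3,4-bis(methoxymethoxy)-2-(3-methylbut-2-en-1-yl)benzene | CC(C)=CCc1c(Br)ccc(OCOC)c1OCOC
A5 | alternative 2 | 7-(methoxymethoxy)-6-methyl-2-[3,4-bis(methoxymethoxy)-2-(3-methylbut-2-en-1-yl)phenyl]-4H-chromen-4-one | CC(C)=CCc1c(-c2cc(=O)c3cc(C)c(OCOC)cc3o2)ccc(OCOC)c1OCOC
A6 | alternative 3 | 1-[2-fluoro-4-(methoxymethoxy)-5-methylphenyl]-2-(methoxymethoxy)-3-[3,4-bis(methoxymethoxy)-2-(3-methylbut-2-en-1-yl)phenyl]propane-1,3-dione, racemic | CC(C)=CCc1c(C(=O)C(OCOC)C(=O)c2cc(C)c(OCOC)cc2F)ccc(OCOC)c1OCOC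
A7 | alternative 3 | 3,7-bis(methoxymethoxy)-6-methyl-2-[3,4-bis(methoxymethoxy)-2-(3-methylbut-2-en-1-yl)phenyl]-4H-chromen-4-one | CC(C)=CCc1c(-c2oc3cc(OCOC)c(C)cc3c(=O)c2OCOC)ccc(OCOC)c1OCOC
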